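C–O cuts: the O8 methacrylate, the O13 acetate, and the butenolide bond O6–C12 (back to a C6/C12 diol). Skeleton cuts: C9–C10 by a retro-Claisen that re-forms O–C2, then C8=C9, the lactone bond C8–O2, C6–C7 and C1–C10.
Enabling feature: in the ring C1–C10, O8 and the C1 carbonyl are 1,4-related across C9–C10, and C10 carries C14. This is the pattern left by a [3,3] shift of C9=C8–O–C2–C1=C10 laid over the eight-membered ring O, C8, C7, C6, C5, C4, C3, C2.
Ring order forward: oxirane C4–C5, then an auxiliary butenolide C8–O–C13 that locks the C7=C11 geometry, then the oxocan-2-one, then the ten-membered carbocycle, then the final butenolide C12–O6.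
Stereochemistry: C4/C5 come from Sharpless epoxidation of nerol. C6 comes from Felkin–Anh/Cornforth addition to the epoxy aldehyde. A temporary C2 centre comes from organocatalytic α-oxyamination and is relayed to C10 in the chair. C8 comes from peripheral hydride delivery.
The cis-oxirane is carried from the start in place of the Z-olefin. In the target its oxygen lies on the olefin face syn to C7 and anti to O6 when H6 eclipses C4=C5, which is the face turned into the ten-membered ring, so a late peracid attack would be expected on the wrong face.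
Key step: step 18

Remarks
- Germacrane numbering is used for all intermediates: ring C1–C10, C11–C13 on C7, C14 on C10, C15 on C4. TBS = tert-butyldimethylsilyl, TBDPS = tert-butyldiphenylsilyl, TIPS = triisopropylsilyl, OTMP = 2,2,6,6-tetramethylpiperidin-1-yloxy.
- Assumption: the imidazolidinone enantiomer named in step 10 shields the same enamine face as in its α-halogenations. If the opposite sense were found, the antipode would be used.

Step 1
Reactants: 1 nerol
Product: 2 (2R,3S)-2,3-epoxynerol
Conditions: Ti(OiPr)4 (cat.), D-(−)-diethyl tartrate (cat.), t-BuOOH, 4 Å molecular sieves, CH2Cl2, −20 °C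
Reagents that add atoms: tert-butyl hydroperoxide, CC(C)(C)OO
Why: Sharpless asymmetric epoxidation touches only the allylic C4=C5 olefin, and with the D-(−)-tartrate it should deliver oxygen to the face that gives the (2R,3S)-epoxy alcohol, which sets C4 (S) and C5 (R) of the target as a cis-oxirane.

Step 2
Reactants: 2 (2R,3S)-2,3-epoxynerol
Product: 3 (2S,3S)-2,3-epoxyneral
Conditions: TEMPO (cat.), PhI(OAc)2, CH2Cl2, rt
Reagents that add atoms: none
Why: The oxoammonium (TEMPO/PhI(OAc)2) oxidation stops at the aldehyde under nearly neutral conditions, so the oxirane, its non-enolisable C5 centre and the prenyl olefin should be left alone.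

Step 3
Reactants: 4 1,3-dihydroxyacetone (sold as its dimer); 5 ethyl (triphenylphosphoranylidene)acetate
Product: 7 4-(hydroxymethyl)furan-2(5H)-one, via dihydroxy enoate 6 (not isolated)
Conditions: CH2Cl2, rt
Reagents that add atoms: ethyl (triphenylphosphoranylidene)acetate, CCOC(=O)C=P(c1ccccc1)(c1ccccc1)c1ccccc1
Why: Wittig olefination of the activated ketone gives an enoate with two equivalent CH2OH arms, and the arm cis to the ester lactonises at once, so ring formation fixes the C7=C11 geometry with C13 inside the ring and C12 outside.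

Step 4
Reactants: 7 4-(hydroxymethyl)furan-2(5H)-one
Product: 8 4-(TBSO-methyl)furan-2(5H)-one
Conditions: TBSCl, imidazole, CH2Cl2, 0 °C → rt
Reagents that add atoms: tert-butyldimethylsilyl chloride, CC(C)(C)[Si](C)(C)Cl
Why: Standard silylation of the primary alcohol masks O12 with a group that is removed later together with the O6 silyl ether.

Step 5
Reactants: 8 4-(TBSO-methyl)furan-2(5H)-one
Product: 10 3-bromo-4-(TBSO-methyl)furan-2(5H)-one, via trans-dibromide 9 (not isolated)
Conditions: Br2, CH2Cl2, rt, dark; then Et3N, 0 °C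
Reagents that add atoms: bromine, BrBr
Why: Bromine addition followed by E1cB loss of HBr (acidic C7–H, tertiary C11–Br) is the usual addition–elimination route to α-bromobutenolides and puts the halogen on C7.

Step 6
Reactants: 10 3-bromo-4-(TBSO-methyl)furan-2(5H)-one
Product: 11 3-bromo-4-(TBSO-methyl)-2-(TIPSO)furan
Conditions: TIPSOTf, Et3N, CH2Cl2, 0 °C
Reagents that add atoms: triisopropylsilyl triflate, CC(C)[Si](OS(=O)(=O)C(F)(F)F)(C(C)C)C(C)C
Why: Soft γ-enolisation with silyl triflate and amine turns the butenolide into a 2-silyloxyfuran, which removes the acidic C13 protons and the electrophilic carbonyl before metalation, while the bulky silyl group disfavours oxygen-to-carbon silyl migration.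

Step 7
Reactants: 11 3-bromo-4-(TBSO-methyl)-2-(TIPSO)furan; 3 (2S,3S)-2,3-epoxyneral
Product: 14 (4S,5R,6R)-epoxy carbinol butenolide, via 3-lithiofuran 12 (not isolated), via silyloxyfuran carbinol 13 (not isolated)
Conditions: n-BuLi, Et2O, −78 °C; then 3, −78 °C; AcOH, −78 °C; then Bu4NF–AcOH (1:1), THF, −78 → 0 °C
Reagents that add atoms: none
Why: Bromine–lithium exchange of a 3-bromo-2-silyloxyfuran gives a geometrically locked α-butenolide anion equivalent; its non-chelated addition to the α,β-epoxy aldehyde should follow the Felkin–Anh/Cornforth model (attack anti to the C5–O bond, past H5) and set 6R, and fluoride-triggered γ-protonation then returns the conjugated butenolide.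

Step 8
Reactants: 14 (4S,5R,6R)-epoxy carbinol butenolide
Product: 15 C6 TBS ether of 14
Conditions: TBSOTf, 2,6-lutidine, CH2Cl2, −78 °C
Reagents that add atoms: tert-butyldimethylsilyl triflate, CC(C)(C)[Si](C)(C)OS(=O)(=O)C(F)(F)F
Why: Silyl triflate with a hindered pyridine silylates crowded secondary epoxy alcohols at low temperature without opening the oxirane or allowing Payne migration.

Step 9
Reactants: 15 C6 TBS ether of 14
Product: 17 C1 aldehyde, via ozonide 16 (not isolated)
Conditions: O3, CH2Cl2, −78 °C (stopped at consumption of 15); then PPh3, −78 °C → rt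
Reagents that add atoms: ozone, [O-][O+]=O
Why: In this ozonolysis with reductive work-up the electron-rich trisubstituted prenyl olefin should react far faster than the tetrasubstituted, lactone-conjugated C7=C11 bond, which exposes C1 as the aldehyde.

Step 10
Reactants: 17 C1 aldehyde
Product: 18 (2R)-2-OTMP aldehyde
Conditions: TEMPO, (5R)-5-benzyl-2,2,3-trimethylimidazolidin-4-one·HBF4 (20 mol %), FeCl3 (10 mol %), NaNO2 (30 mol %), O2, DMF, −10 °C
Reagents that add atoms: TEMPO, CC1(C)CCCC(C)(C)N1[O]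
Why: In the enamine-catalysed α-oxyamination TEMPO is taken up on the unshielded enamine face, so the catalyst sets 2R, and the alkoxyamine serves as a base- and nucleophile-stable protecting group for O2.

Step 11
Reactants: 18 (2R)-2-OTMP aldehyde; 19 ethylmagnesium bromide
Product: 20 C1 carbinol (epimers at C1)
Conditions: EtMgBr, THF, −78 °C; aq NH4Cl
Reagents that add atoms: ethylmagnesium bromide, CC[Mg]Br
Why: Grignard addition to the aldehyde at −78 °C should outrun attack on the hindered butenolide and brings in C10 and C14; the new C1 centre does not matter because it is oxidised in step 13.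

Step 12
Reactants: 20 C1 carbinol
Product: 23 C8 acid with O13-TBDPS, via sodium hydroxy carboxylate 21 (not isolated), via bis-TBDPS derivative 22 (not isolated)
Conditions: NaOH (1.0 equiv), THF–H2O, 0 °C; evaporate; TBDPSCl, imidazole, DMF, 0 °C → rt; then K2CO3 (cat.), MeOH–H2O, 0 °C; pH 5 buffer
Reagents that add atoms: sodium hydroxide, [Na+].[OH-]; tert-butyldiphenylsilyl chloride, CC(C)(C)[Si](Cl)(c1ccccc1)c1ccccc1
Why: Saponification followed by silylation, as used for rigid cis-hydroxy acids of the phthalide type, opens the auxiliary butenolide to a salt that cannot relactonise, caps primary O13 (and the carboxylate) in preference to the hindered C1 carbinol, and frees the acid by mild silyl-ester hydrolysis with the C7=C11 geometry unchanged; this is done before any epimerisable ketone is present.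

Step 13
Reactants: 23 C8 acid with O13-TBDPS
Product: 24 C1 keto acid
Conditions: Dess–Martin periodinane, CH2Cl2, 0 °C → rt
Reagents that add atoms: none
Why: Dess–Martin oxidation converts the secondary carbinol into the ethyl ketone under non-basic conditions, which tolerate the free acid, the alkoxyamine and the oxirane and should not epimerise C2.

Step 14
Reactants: 24 C1 keto acid
Product: 25 (2R)-hydroxy keto acid (seco acid)
Conditions: Zn, AcOH–THF–H2O (1:4:1), 0 °C → rt
Reagents that add atoms: none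
Why: Reductive N–O cleavage of an α-carbonyl alkoxyamine with Zn/AcOH frees the C2 hydroxyl with retention, and the short, dilute acid exposure should spare the silyl ethers and the oxirane.

Step 15
Reactants: 25 (2R)-hydroxy keto acid
Product: 27 eight-membered keto lactone, via mixed anhydride 26 (not isolated)
Conditions: 2-methyl-6-nitrobenzoic anhydride, DMAP, CH2Cl2 (about 1 mM, slow addition), rt
Reagents that add atoms: none
Why: Shiina macrolactonisation is established for eight-membered lactones, and here the cis-oxirane and the sp2 atoms C7 and C8 remove rotors and hold O2 near C8, so the acyl–oxygen closure should compete with oligomerisation.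

Step 16
Reactants: 27 eight-membered keto lactone
Product: 29 (Z)-C1 silyl enol ether lactone, via potassium enolate 28 (not isolated)
Conditions: TBSCl (3 equiv), then KN(SiMe3)2 (1.1 equiv, slow), THF, −78 °C
Reagents that add atoms: tert-butyldimethylsilyl chloride, CC(C)(C)[Si](C)(C)Cl
Why: Kinetic deprotonation by the bulky amide should take place at the open C10 methylene and not at the tertiary C2–H, should favour the Z(O)-enolate, and is trapped at once by the silyl chloride already present, before the enolate can attack the lactone; silyl triflate is avoided because of the oxirane.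

Step 17
Reactants: 29 (Z)-C1 silyl enol ether lactone
Product: 30 2-methylene oxocane
Conditions: Cp2TiMe2 (3 equiv), toluene, 75 °C, dark
Reagents that add atoms: dimethyltitanocene, [CH3-].[CH3-].[Ti+4].c1cc[cH-]c1.c1cc[cH-]c1
Why: In the Petasis methylenation, thermally generated Cp2Ti=CH2 converts the only carbonyl group left, the lactone C8=O, into the exocyclic enol ether C8=C9 without acid or base, which silyl enol ether, silyl ethers and oxirane should survive.

Step 18
Reactants: 30 2-methylene oxocane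
Product: 31 ten-membered C8 enone with C1 silyl enol ether
Conditions: mesitylene (0.01 M, degassed), Et3N (trace), base-washed sealed tube, 160 °C
Reagents that add atoms: none
Why: A concerted suprafacial [3,3]-sigmatropic (aliphatic Claisen) shift runs through C9=C8–O–C2–C1=C10, so C9–C10 forms as O–C2 breaks, driven by the new C8 carbonyl conjugated with C7=C11. The closest known reaction type is the methylenation–Claisen enlargement of 6-alkenyl-2-methylenetetrahydropyrans to cyclooctenones; here the carbocycle C1–C10 closes by two-atom ring expansion of the oxocane, its two exocyclic π-termini being joined while the ring opens at O–C2, and not by end-to-end cyclisation. Because C3 and C7 are tied by the short C4–C5–C6 bridge with its cis-oxirane, only a chair with C3 pseudo-axial on C2 is within reach, so the new C1=C2 enol ether should carry C3 and C10 cis, a geometry that is erased on hydrolysis. In that chair the (2R) centre decides which face of C1=C10 meets C9 and the (Z)-enol ether keeps C14 pseudo-equatorial, which together should give 10S. The step needs chair over boat and [3,3] over [1,3] or 1,5-hydrogen shifts, and these are secured by the bridge, by the equatorial methyl group and by the acid-free medium. The siloxy group on the central allyl carbon C1 slows such shifts, hence the high temperature, which silyl ethers and oxirane should tolerate.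

Step 19
Reactants: 31 ten-membered C8 enone with C1 silyl enol ether
Product: 32 (8R)-allylic alcohol
Conditions: i-Bu2AlH, CH2Cl2, −78 °C; aq potassium sodium tartrate
Reagents that add atoms: none
Why: In this 1,2-reduction of the twisted enone, hydride should reach C8 from the ring periphery on the C13 side of a conformer in which C5 and C9 leave the C6–C7–C8 plane on opposite faces, which places O8 cis to O6 (8R); the aprotic medium spares the silyl enol ether.

Step 20
Reactants: 32 (8R)-allylic alcohol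
Product: 33 C8 methacrylate
Conditions: methacrylic anhydride, DMAP, Et3N, CH2Cl2, 0 °C → rt
Reagents that add atoms: methacrylic anhydride, C=C(C)C(=O)OC(=O)C(C)=C
Why: DMAP-catalysed acylation esterifies the only free hydroxyl with retention at C8.

Step 21
Reactants: 33 C8 methacrylate
Product: 34 C1 ketone C6,C12-diol
Conditions: HF·pyridine, pyridine, THF, 0 °C → rt
Reagents that add atoms: none
Why: Buffered HF cleaves the silyl enol ether and both TBS ethers much faster than the primary TBDPS ether, a graded desilylation that trisubstituted oxiranes are known to survive; protonation at C2 creates no stereocentre.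

Step 22
Reactants: 34 C1 ketone C6,C12-diol
Product: 36 butenolide with O13-TBDPS, via lactol 35 (not isolated)
Conditions: TEMPO (cat.), PhI(OAc)2 (2.5 equiv), CH2Cl2, rt
Reagents that add atoms: none
Why: In the TEMPO/PhI(OAc)2 oxidative lactonisation the primary allylic C12 alcohol is oxidised first, the cis C6 hydroxyl closes the lactol, and a second oxidation gives the butenolide, with O13 still capped so that only C12 is oxidised.

Step 23
Reactants: 36 butenolide with O13-TBDPS
Product: 37 C13 alcohol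
Conditions: Bu4NF, AcOH, THF, 0 °C → rt
Reagents that add atoms: none
Why: Acetic-acid-buffered fluoride removes the remaining silyl ether without basic conditions that could epimerise C10 or shift the methacrylate.

Step 24
Reactants: 37 C13 alcohol
Product: 38 target CNP0128625.1
Conditions: Ac2O, pyridine, DMAP (cat.), CH2Cl2, 0 °C
Reagents that add atoms: acetic anhydride, CC(=O)OC(C)=O
Why: Standard acetylation of the primary allylic alcohol completes the target without touching any stereocentre.

Compound list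
1 | nerol, (2Z)-3,7-dimethylocta-2,6-dien-1-ol | CC(C)=CCC/C(C)=C\CO | starting material
2 | (2R,3S)-2,3-epoxynerol (4S,5R in ring numbering; cis-oxirane) | CC(C)=CCC[C@]1(C)O[C@@H]1CO | intermediate
3 | (2S,3S)-2,3-epoxyneral (same geometry as 2; the C5 descriptor changes because CHO outranks C4) | CC(C)=CCC[C@]1(C)O[C@@H]1C=O | intermediate
4 | 1,3-dihydroxyacetone | OCC(=O)CO | starting material
5 | ethyl (triphenylphosphoranylidene)acetate | CCOC(=O)C=P(c1ccccc1)(c1ccccc1)c1ccccc1 | starting material
6 | ethyl 4-hydroxy-3-(hydroxymethyl)but-2-enoate | CCOC(=O)C=C(CO)CO | intermediate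
7 | 4-(hydroxymethyl)furan-2(5H)-one | O=C1C=C(CO)CO1 | intermediate
8 | 4-(TBSO-methyl)furan-2(5H)-one | O=C1C=C(CO[Si](C)(C)C(C)(C)C)CO1 | intermediate
9 | trans-3,4-dibromo-4-(TBSO-methyl)dihydrofuran-2-one (racemic, one enantiomer drawn) | O=C1OC[C@](Br)(CO[Si](C)(C)C(C)(C)C)[C@@H]1Br | intermediate
10 | 3-bromo-4-(TBSO-methyl)furan-2(5H)-one | O=C1OCC(CO[Si](C)(C)C(C)(C)C)=C1Br | intermediate
11 | 3-bromo-4-(TBSO-methyl)-2-(TIPSO)furan | CC(C)[Si](Oc1occ(CO[Si](C)(C)C(C)(C)C)c1Br)(C(C)C)C(C)C | intermediate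
12 | 3-lithio-4-(TBSO-methyl)-2-(TIPSO)furan | CC(C)[Si](Oc1occ(CO[Si](C)(C)C(C)(C)C)c1[Li])(C(C)C)C(C)C | intermediate
13 | (4S,5R,6R)-carbinol bearing the 2-(TIPSO)furan-3-yl group on C6 | CC(C)=CCC[C@]1(C)O[C@@H]1[C@H](O)c1c(CO[Si](C)(C)C(C)(C)C)coc1O[Si](C(C)C)(C(C)C)C(C)C | intermediate
14 | 3-[(R)-hydroxy{(2R,3S)-3-methyl-3-(4-methylpent-3-enyl)oxiran-2-yl}methyl]-4-(TBSO-methyl)furan-2(5H)-one | CC(C)=CCC[C@]1(C)O[C@@H]1[C@H](O)C1=C(CO[Si](C)(C)C(C)(C)C)COC1=O | intermediate
15 | C6 TBS ether of 14 | CC(C)=CCC[C@]1(C)O[C@@H]1[C@H](O[Si](C)(C)C(C)(C)C)C1=C(CO[Si](C)(C)C(C)(C)C)COC1=O | intermediate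
16 | 1,2,4-trioxolane (ozonide) of the prenyl olefin of 15 | CC1(C)OOC(CC[C@]2(C)O[C@@H]2[C@H](O[Si](C)(C)C(C)(C)C)C2=C(CO[Si](C)(C)C(C)(C)C)COC2=O)O1 | intermediate
17 | C1 aldehyde (4S,5R,6R), auxiliary butenolide intact | O=CCC[C@]1(C)O[C@@H]1[C@H](O[Si](C)(C)C(C)(C)C)C1=C(CO[Si](C)(C)C(C)(C)C)COC1=O | intermediate
18 | (2R)-2-OTMP aldehyde | O=C[C@H](ON1C(C)(C)CCCC1(C)C)C[C@]1(C)O[C@@H]1[C@H](O[Si](C)(C)C(C)(C)C)C1=C(CO[Si](C)(C)C(C)(C)C)COC1=O | intermediate
19 | ethylmagnesium bromide | CC[Mg]Br | starting material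
20 | C1 carbinol (2R; both C1 epimers) | CCC(O)[C@H](ON1C(C)(C)CCCC1(C)C)C[C@]1(C)O[C@@H]1[C@H](O[Si](C)(C)C(C)(C)C)C1=C(CO[Si](C)(C)C(C)(C)C)COC1=O | intermediate
21 | sodium C8 carboxylate with free O13–H (C13 cis to C8, C12 cis to C6) | CCC(O)[C@H](ON1C(C)(C)CCCC1(C)C)C[C@]1(C)O[C@@H]1[C@H](O[Si](C)(C)C(C)(C)C)/C(C(=O)[O-])=C(/CO)CO[Si](C)(C)C(C)(C)C.[Na+] | intermediate
22 | TBDPS ester and O13-TBDPS ether | CCC(O)[C@H](ON1C(C)(C)CCCC1(C)C)C[C@]1(C)O[C@@H]1[C@H](O[Si](C)(C)C(C)(C)C)/C(C(=O)O[Si](c1ccccc1)(c1ccccc1)C(C)(C)C)=C(/CO[Si](c1ccccc1)(c1ccccc1)C(C)(C)C)CO[Si](C)(C)C(C)(C)C | intermediate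
23 | C8 acid, O13-TBDPS, O12- and O6-TBS, free C1 carbinol | CCC(O)[C@H](ON1C(C)(C)CCCC1(C)C)C[C@]1(C)O[C@@H]1[C@H](O[Si](C)(C)C(C)(C)C)/C(C(=O)O)=C(/CO[Si](c1ccccc1)(c1ccccc1)C(C)(C)C)CO[Si](C)(C)C(C)(C)C | intermediate
24 | C1 ethyl ketone, (2R)-OTMP, C8 acid | CCC(=O)[C@H](ON1C(C)(C)CCCC1(C)C)C[C@]1(C)O[C@@H]1[C@H](O[Si](C)(C)C(C)(C)C)/C(C(=O)O)=C(/CO[Si](c1ccccc1)(c1ccccc1)C(C)(C)C)CO[Si](C)(C)C(C)(C)C | intermediate
25 | (2R)-hydroxy keto acid (seco acid) | CCC(=O)[C@H](O)C[C@]1(C)O[C@@H]1[C@H](O[Si](C)(C)C(C)(C)C)/C(C(=O)O)=C(/CO[Si](c1ccccc1)(c1ccccc1)C(C)(C)C)CO[Si](C)(C)C(C)(C)C | intermediate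
26 | mixed anhydride of 25 with 2-methyl-6-nitrobenzoic acid | CCC(=O)[C@H](O)C[C@]1(C)O[C@@H]1[C@H](O[Si](C)(C)C(C)(C)C)/C(C(=O)OC(=O)c1c(C)cccc1[N+](=O)[O-])=C(/CO[Si](c1ccccc1)(c1ccccc1)C(C)(C)C)CO[Si](C)(C)C(C)(C)C | intermediate
27 | oxocan-2-one (ring O, C8, C7, C6, C5, C4, C3, C2) with propanoyl on (2R)-C2, cis-4,5-oxirane, (6R)-OTBS, exocyclic C7=C11 | O=C1O[C@@H](C(=O)CC)C[C@]2(C)O[C@@H]2[C@H](O[Si](C)(C)C(C)(C)C)/C1=C(/CO[Si](c1ccccc1)(c1ccccc1)C(C)(C)C)CO[Si](C)(C)C(C)(C)C | intermediate
28 | potassium Z(O)-enolate of 27 (C1=C10) | O=C1O[C@@H](/C([O-])=C/C)C[C@]2(C)O[C@@H]2[C@H](O[Si](C)(C)C(C)(C)C)/C1=C(/CO[Si](c1ccccc1)(c1ccccc1)C(C)(C)C)CO[Si](C)(C)C(C)(C)C.[K+] | intermediate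
29 | lactone with (Z)-1-(TBSO)prop-1-enyl on (2R)-C2 | O=C1O[C@@H](/C(O[Si](C)(C)C(C)(C)C)=C/C)C[C@]2(C)O[C@@H]2[C@H](O[Si](C)(C)C(C)(C)C)/C1=C(/CO[Si](c1ccccc1)(c1ccccc1)C(C)(C)C)CO[Si](C)(C)C(C)(C)C | intermediate
30 | 2-methylene oxocane (C8=C9 exocyclic), (2R), (Z)-enol ether, cis-4,5-oxirane, (6R) | C=C1O[C@@H](/C(O[Si](C)(C)C(C)(C)C)=C/C)C[C@]2(C)O[C@@H]2[C@H](O[Si](C)(C)C(C)(C)C)/C1=C(/CO[Si](c1ccccc1)(c1ccccc1)C(C)(C)C)CO[Si](C)(C)C(C)(C)C | intermediate
31 | ten-membered C8 enone, (10S)-methyl, (1E)-C1=C2 TBS enol ether (C3 and C10 cis), cis-4,5-oxirane, (6R) | O=C1C[C@H](C)/C(O[Si](C)(C)C(C)(C)C)=C\C[C@]2(C)O[C@@H]2[C@H](O[Si](C)(C)C(C)(C)C)/C1=C(/CO[Si](c1ccccc1)(c1ccccc1)C(C)(C)C)CO[Si](C)(C)C(C)(C)C | intermediate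
32 | (8R)-allylic alcohol of 31 | O[C@@H]1C[C@H](C)/C(O[Si](C)(C)C(C)(C)C)=C\C[C@]2(C)O[C@@H]2[C@H](O[Si](C)(C)C(C)(C)C)/C1=C(/CO[Si](c1ccccc1)(c1ccccc1)C(C)(C)C)CO[Si](C)(C)C(C)(C)C | intermediate
33 | (8R)-methacrylate of 32 | C=C(C)C(=O)O[C@@H]1C[C@H](C)/C(O[Si](C)(C)C(C)(C)C)=C\C[C@]2(C)O[C@@H]2[C@H](O[Si](C)(C)C(C)(C)C)/C1=C(/CO[Si](c1ccccc1)(c1ccccc1)C(C)(C)C)CO[Si](C)(C)C(C)(C)C | intermediate
34 | C1 ketone, free (6R)-OH and C12-OH, O13-TBDPS | C=C(C)C(=O)O[C@@H]1C[C@H](C)C(=O)CC[C@]2(C)O[C@@H]2[C@H](O)/C1=C(/CO[Si](c1ccccc1)(c1ccccc1)C(C)(C)C)CO | intermediate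
35 | C12 lactol (anomers) | C=C(C)C(=O)O[C@@H]1C[C@H](C)C(=O)CC[C@]2(C)O[C@@H]2[C@@H]2OC(O)C(CO[Si](c3ccccc3)(c3ccccc3)C(C)(C)C)=C21 | intermediate
36 | 6,12-butenolide with O13-TBDPS | C=C(C)C(=O)O[C@@H]1C[C@H](C)C(=O)CC[C@]2(C)O[C@@H]2[C@@H]2OC(=O)C(CO[Si](c3ccccc3)(c3ccccc3)C(C)(C)C)=C21 | intermediate
37 | 13-hydroxy butenolide | C=C(C)C(=O)O[C@@H]1C[C@H](C)C(=O)CC[C@]2(C)O[C@@H]2[C@@H]2OC(=O)C(CO)=C21 | intermediate
38 | CNP0128625.1, (4S,5R,6R,8R,10S) | C=C(C)C(=O)O[C@@H]1C[C@H](C)C(=O)CC[C@]2(C)O[C@@H]2[C@@H]2OC(=O)C(COC(C)=O)=C21 | target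

Total step count: 24.
Longest linear sequence: 22 steps, from 1,3-dihydroxyacetone 4 (20 steps from nerol 1).

Steps most likely to fail

Step 18. The shift may be too slow, because the siloxy group on C1 retards it and the bridged chair is strained, so thermal decay of the dienol ether could compete. A boat could also erode the selectivity at C10.
Fallback, from 30 back to 31: the same C9–C10 bond would be made by an oxidative, non-pericyclic closure of a six-membered ring.
- Anodic coupling of the two enol ethers of 30 (carbon anode, LiClO4, 2,6-lutidine, MeOH–THF, constant current) should join C9 to C10 while O–C2 stays intact. Methanol would be trapped at C8 and the silyl group lost from O1. The product would be the oxa-bridged keto ketal F1.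
- SmI2 (2 equiv, THF–HMPA, −78 °C) would then cleave the α-keto C2–O bond.
- The regiodefined samarium enolate would be silylated in the same flask with TBSCl, and the C8 hemiketal would collapse to the ketone, which gives 31. A C1=C2 geometric isomer would converge at 34.

Step 15. Oligomerisation and slow acyl transfer are likely, since the acyl donor is tetrasubstituted and hindered and the α-ketol hydroxyl is a weak nucleophile. Prolonged contact with DMAP could epimerise C2.
Fallback, from 17 back to 27: the alcohol would be activated instead of the acid, so the ring closes at O–C2 by SN2.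
- Step 10 with the (5S)-imidazolidinone would give the (2S)-OTMP aldehyde F2.
- EtMgBr would give the carbinol F3.
- The sequence of step 12 would run through the sodium salt F4 and the bis-TBDPS derivative F5 to the hydroxy acid F6.
- Dess–Martin oxidation would give the keto acid F7.
- Zn/AcOH would give the (2S)-seco acid F8.
- Mitsunobu macrolactonisation (PPh3, DIAD, toluene, high dilution) would let the carboxylate displace the activated α-keto oxyphosphonium at C2 with inversion, which gives (2R)-27.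

Step 19. The facial selectivity at C8 may be poor or reversed if the ring reacts through a conformer with C5 and C9 on the same side.
Fallback, from 31 back to 33: C8 would be set by inversion instead of by the hydride face. The 8-epi alcohol F9 from the reduction would be esterified with methacrylic acid under Mitsunobu conditions (PPh3, DIAD, THF). This inverts C8 and installs the methacrylate in one operation, and the tetrasubstituted C7=C11 bond disfavours the SN2′ path.

Further compounds
F1 | step 18 | oxa-bridged (O between C2 and C8) C1 keto C8 methyl ketal, C9–C10 bond formed | CO[C@]12C[C@H](C)C(=O)[C@H](O1)C[C@]3(C)O[C@@H]3[C@H](O[Si](C)(C)C(C)(C)C)/C2=C(/CO[Si](c4ccccc4)(c4ccccc4)C(C)(C)C)CO[Si](C)(C)C(C)(C)C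
F2 | step 15 | (2S)-2-OTMP aldehyde | O=C[C@@H](ON1C(C)(C)CCCC1(C)C)C[C@]1(C)O[C@@H]1[C@H](O[Si](C)(C)C(C)(C)C)C1=C(CO[Si](C)(C)C(C)(C)C)COC1=O
F3 | step 15 | (2S)-C1 carbinol | CCC(O)[C@@H](ON1C(C)(C)CCCC1(C)C)C[C@]1(C)O[C@@H]1[C@H](O[Si](C)(C)C(C)(C)C)C1=C(CO[Si](C)(C)C(C)(C)C)COC1=O
F4 | step 15 | (2S)-sodium hydroxy carboxylate | CCC(O)[C@@H](ON1C(C)(C)CCCC1(C)C)C[C@]1(C)O[C@@H]1[C@H](O[Si](C)(C)C(C)(C)C)/C(C(=O)[O-])=C(/CO)CO[Si](C)(C)C(C)(C)C.[Na+]
F5 | step 15 | (2S)-bis-TBDPS derivative | CCC(O)[C@@H](ON1C(C)(C)CCCC1(C)C)C[C@]1(C)O[C@@H]1[C@H](O[Si](C)(C)C(C)(C)C)/C(C(=O)O[Si](c1ccccc1)(c1ccccc1)C(C)(C)C)=C(/CO[Si](c1ccccc1)(c1ccccc1)C(C)(C)C)CO[Si](C)(C)C(C)(C)C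
F6 | step 15 | (2S)-hydroxy acid | CCC(O)[C@@H](ON1C(C)(C)CCCC1(C)C)C[C@]1(C)O[C@@H]1[C@H](O[Si](C)(C)C(C)(C)C)/C(C(=O)O)=C(/CO[Si](c1ccccc1)(c1ccccc1)C(C)(C)C)CO[Si](C)(C)C(C)(C)C
F7 | step 15 | (2S)-keto acid | CCC(=O)[C@@H](ON1C(C)(C)CCCC1(C)C)C[C@]1(C)O[C@@H]1[C@H](O[Si](C)(C)C(C)(C)C)/C(C(=O)O)=C(/CO[Si](c1ccccc1)(c1ccccc1)C(C)(C)C)CO[Si](C)(C)C(C)(C)C
F8 | step 15 | (2S)-hydroxy keto acid | CCC(=O)[C@@H](O)C[C@]1(C)O[C@@H]1[C@H](O[Si](C)(C)C(C)(C)C)/C(C(=O)O)=C(/CO[Si](c1ccccc1)(c1ccccc1)C(C)(C)C)CO[Si](C)(C)C(C)(C)C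
F9 | step 19 | (8S)-allylic alcohol (8-epi-32) | O[C@H]1C[C@H](C)/C(O[Si](C)(C)C(C)(C)C)=C\C[C@]2(C)O[C@@H]2[C@H](O[Si](C)(C)C(C)(C)C)/C1=C(/CO[Si](c1ccccc1)(c1ccccc1)C(C)(C)C)CO[Si](C)(C)C(C)(C)C
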